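At early times in this flask Z caps Q with a half-life of 0.23 min, shorter than the 0.96 min of linking, so G starts with a lead over Q, and the question is how long that lead lasts.

    Q + G → Q.G (k1 = 0.0240 M⁻¹ s⁻¹)
    Q + Z → Q.Z (k2 = 5.06 M⁻¹ s⁻¹)
    G → L (k3 = 1.27 × 10⁻⁴ s⁻¹)
    G + E → G.E (k4 = 0.00156 M⁻¹ s⁻¹)

Q 0.50 M; G 0.500 M; Z 10.0 mM; E 0.0250 M; time 40 min

- each monomer carries two end groups and Z one, which caps an end: a chain counts once for every two ends that are left, dead ends included; the units are half of the end groups of the two monomers charged
- run time (flask): 40 min

- whether the average number of monomer units in a chain (unreacted monomers counted as chains of one) reaches 5.0 by 40 min (no / yes)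
- average number of monomer units in a chain (unreacted monomers counted as chains of one) at 40 min

*How do you count chains?* Each link removes one chain, and dead ends stay counted. Since Q and G are charged equally, the chain concentration C equals the Q left plus Q.Z, and the length is 0.50 M divided by C.

*What competes with linking?* G has two side routes, which together act as one pseudo-first-order loss. Dividing their rate constant, with E at its charge, by the linking constant gives 6.92 mM. This is the loss concentration s, the level of Q at which G goes equally to links and to loss. The capped Q starts at Qc = 0.490 M, far above s, so at first nearly all of the G used goes into links.

*When does the lead vanish?* Dividing the rate of G by that of Q gives dG/dQ = 1 + s/Q, so the G lost is s ln(Qc/Q). That loss equals the lead of 10.0 mM at Q = 0.115 M. Treating Q and G as equal, I put this near 4.60 min, and from there G is the limiting reagent.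

*And the length?* A length of 5.0 needs C = 0.100 M, which the same equal-ends reckoning puts at about 6.30 min, so my answer is yes. *Your weak spot?* Equal ends overstate linking after 4.60 min; they give about 18.7 at 40 min, and I expect a length somewhat under that.

The forecast answers yes with a length of 16, on the ground that the slow loss of G “has overtaken the small G excess and starved the reaction”.

The answer for this flask is yes: the length reaches 5.0 at 6.24 min and stands at 15.9 at 40 min. Q then stands at 0.0215 M, and s ln(Qc/Q) at that level comes to 0.0216 M, while L and G.E together hold 0.0211 M.

Its constants were chosen freely, and the outcome is calculated.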